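The furan-2,5-dione ring of the target is read as an internal alkyne that has taken up two molecules of CO2. Ring carbons C3 (bearing the acetoxytetradecyl chain) and C4 (bearing the methyl group) are the former alkyne carbons, and the carbonyl carbons C2 and C5 come from CO2. A nickel-catalysed reductive double carboxylation therefore forms both carbonyl–alkene bonds, C2–C3 and C5–C4, in one operation on the ring-free precursor heptadec-15-yn-1-yl acetate. The resulting cis-diacid closes to the anhydride on acidic work-up. The alkyne is assembled by alkylation of 1-propynyllithium with 14-bromotetradecan-1-ol and acetylation, so the key step is the last step.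

Key step: step 3

Remark: 14-bromotetradecan-1-ol and solid 1-propynyllithium are taken as catalogue chemicals. The target has no stereocentre; its only stereochemical element is the ring-enforced cis alkene.

Step 1
Reactants: 1 14-bromotetradecan-1-ol; 2 1-propynyllithium
Product: 5 heptadec-15-yn-1-ol, via lithium 14-bromotetradecan-1-olate 3 (not isolated), via lithium heptadec-15-yn-1-olate 4 (not isolated)
Conditions: 2 (2.5 equiv), THF/DMPU, 0 °C to rt; then H2O
Reagents that add atoms: none
Why: Alkylation of a lithium acetylide (SN2 at a primary bromide) in a dipolar medium, in which the first equivalent of 2 only removes the hydroxyl proton to give alkoxide 3, whose O-alkylation is much slower than C-alkylation by the unhindered acetylide, so that a second equivalent displaces bromide to give 4, which is protonated on quench.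

Step 2
Reactants: 5 heptadec-15-yn-1-ol
Product: 6 heptadec-15-yn-1-yl acetate
Conditions: Ac2O, pyridine, DMAP (cat.), CH2Cl2, 0 °C to rt
Reagents that add atoms: acetic anhydride, CC(=O)OC(C)=O
Why: DMAP-catalysed O-acylation of a primary alcohol through the N-acetylpyridinium ion, to which the internal alkyne is inert.

Step 3
Reactants: 6 heptadec-15-yn-1-yl acetate
Product: 9 Aspergillus acid E (14-(4-methyl-2,5-dioxo-2,5-dihydrofuran-3-yl)tetradecyl acetate), via zinc maleate salt 7 (not isolated), via maleic diacid 8 (not isolated)
Conditions: Ni(acac)2(bpy) (10 mol %; acac = acetylacetonate, bpy = 2,2'-bipyridine), Zn powder (3 equiv), MgBr2 (3 equiv), 3 Å MS, CO2 (1 atm), DMF, rt; then cold 1 M HCl, EtOAc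
Reagents that add atoms: carbon dioxide, O=C=O (two molecules)
Why: Zn reduces Ni(acac)2(bpy) to a zerovalent nickel–bipyridine species, which couples the alkyne of 6 with one CO2 by oxidative cyclisation to a five-membered oxanickelacyclopentenone of divalent nickel (first carbonyl–alkene C–C bond), after which one-electron reduction to monovalent nickel and MgBr2 activation of a second CO2 allow insertion into the remaining nickel–vinyl bond (second C–C bond) and further reduction releases the cis-dicarboxylate 7 with return of zerovalent nickel. The closest known reaction type is exactly this nickel-catalysed reductive double carboxylation of internal dialkyl alkynes with CO2, the catalytic form of stoichiometric nickelalactone chemistry. The one ring of the target is closed after the C–C bond formation: acidification gives diacid 8, whose cis carboxyl groups condense by 5-exo-trig O-acylation with loss of water, as 2,3-dialkylmaleic acids do spontaneously. No stereocentre is formed, and the only stereochemical element, the cis geometry of the tetrasubstituted alkene, follows from syn delivery of both carboxyl groups through the metallacycle and is then locked in the ring. The step needs double carboxylation to outrun protonation of the nickel–vinyl bond (which would give an acrylic acid) and alkyne cyclotrimerisation, which MgBr2, excess Zn, molecular sieves and the CO2 atmosphere should secure, while the regiochemistry of the first insertion is immaterial because both alkyne carbons end up carboxylated. The primary alkyl acetate offers zerovalent nickel no activated C–O bond and is not reduced by Zn, so it should survive the reaction and the brief cold dilute HCl work-up.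

Compound list
1 | 14-bromotetradecan-1-ol | OCCCCCCCCCCCCCCBr | starting material
2 | 1-propynyllithium | [Li]C#CC | starting material
3 | lithium 14-bromotetradecan-1-olate | [Li+].[O-]CCCCCCCCCCCCCCBr | intermediate (not isolated)
4 | lithium heptadec-15-yn-1-olate | [Li+].[O-]CCCCCCCCCCCCCCC#CC | intermediate (not isolated)
5 | heptadec-15-yn-1-ol | OCCCCCCCCCCCCCCC#CC | intermediate
6 | heptadec-15-yn-1-yl acetate | CC(=O)OCCCCCCCCCCCCCCC#CC | intermediate
7 | zinc (Z)-2-(14-acetoxytetradecyl)-3-methylbut-2-enedioate (zinc maleate salt; simplest formulation of the metal carboxylate) | [Zn+2].CC(=O)OCCCCCCCCCCCCCC/C(C(=O)[O-])=C(\C)C(=O)[O-] | intermediate (not isolated)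
8 | (Z)-2-(14-acetoxytetradecyl)-3-methylbut-2-enedioic acid (maleic diacid) | CC(=O)OCCCCCCCCCCCCCC/C(C(=O)O)=C(\C)C(=O)O | intermediate (not isolated)
9 | Aspergillus acid E, 14-(4-methyl-2,5-dioxo-2,5-dihydrofuran-3-yl)tetradecyl acetate | CC(=O)OCCCCCCCCCCCCCCC1=C(C)C(=O)OC1=O | target

Total step count: 3
Longest linear sequence: 3 steps (1 → 5 → 6 → 9)

Steps most likely to fail

1. Step 3 (key step). The second CO2 insertion may be outrun by protonation of the nickel–vinyl intermediate, which stops the reaction at single carboxylation, or by nickel-mediated oligomerisation of the alkyne. The fallback keeps the same two bond formations but switches from reductive carboxylation with CO2 to oxidative carbonylation with CO. It sets out from 6 and comes back at 9. Palladium-catalysed oxidative bis(methoxycarbonylation) of 6 (Pd(OCOCF3)2, N,N'-diaryl α-diimine ligand, p-benzoquinone, cat. p-TsOH, CO 4 bar, MeOH/THF, rt) should give dimethyl (Z)-2-(14-acetoxytetradecyl)-3-methylbut-2-enedioate F1 by syn addition of two methoxycarbonyl groups at divalent palladium. Saponification of all three esters (LiOH, THF/H2O, then HCl) should give, after spontaneous ring closure of the dialkylmaleic acid, 3-(14-hydroxytetradecyl)-4-methylfuran-2,5-dione F2. Acetylation (Ac2O, pyridine, DMAP) should then restore the acetate, re-close any open diacid and give 9.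

2. Step 1. The alkoxide formed first may aggregate and slow the substitution, and E2 elimination by the basic acetylide may compete with SN2 displacement. The fallback replaces the SN2 step by a cross-coupling that tolerates an ester, so the acetate is installed first. It sets out from 1 and comes back at 6. Acetylation of 1 (Ac2O, pyridine, DMAP) should give 14-bromotetradecyl acetate F3. Nickel-catalysed alkyl–alkynyl Kumada coupling of F3 with commercial 1-propynylmagnesium bromide (pincer complex NiCl[N(C6H4-2-NMe2)2] cat., bis[2-(dimethylamino)ethyl] ether, THF, rt, slow addition of the Grignard reagent) should give 6 directly, with step 2 no longer needed.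

3. Step 2. Acyl transfer to the waxy long-chain alcohol may stall at incomplete conversion through poor solubility at low temperature. The fallback forms the ester C–O bond by substitution at carbon instead of acylation at oxygen. It sets out from 5 and comes back at 6. Mesylation (MsCl, Et3N, CH2Cl2, 0 °C) should give heptadec-15-yn-1-yl methanesulfonate F4, and displacement with CsOAc (DMF, 60 °C) should give 6.

Further compounds
F1 | step 3 | dimethyl (Z)-2-(14-acetoxytetradecyl)-3-methylbut-2-enedioate | CC(=O)OCCCCCCCCCCCCCC/C(C(=O)OC)=C(\C)C(=O)OC
F2 | step 3 | 3-(14-hydroxytetradecyl)-4-methylfuran-2,5-dione | OCCCCCCCCCCCCCCC1=C(C)C(=O)OC1=O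
F3 | step 1 | 14-bromotetradecyl acetate | CC(=O)OCCCCCCCCCCCCCCBr
F4 | step 2 | heptadec-15-yn-1-yl methanesulfonate | CS(=O)(=O)OCCCCCCCCCCCCCCC#CC
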